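**Late times.** Late in a run target goes on to over-reaction product, but target's half-life by that step, 3.8 min with north-west's charges, is longer than the 30 s we stop at. So we reckon the chain's rate and leave over-reaction out.

| flask | substrate | partner | initiator | time |
|---|---|---|---|---|
| north-east | 5.0 mM | 4.00 equiv | 4.4 mol% | 30 s |
| south | 5.0 mM | 4.00 equiv | 2.2 mol% | 30 s |
| north-west | 5.0 mM | 4.00 equiv | 1.1 mol% | 30 s |

- which of these there is most of at the end, counted by the substrate in it, north-east (over-reaction product / target / substrate / first chain carrier)
- which of these there is most of at the end, counted by the substrate in it, south (over-reaction product / target / substrate / first chain carrier)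
- which of these there is most of at the end, counted by the substrate in it, north-west (over-reaction product / target / substrate / first chain carrier)
- how much there is at the end of the one of these that leads, in percent of the substrate charged: north-east
- how much there is at the end of the one of these that leads, in percent of the substrate charged: south
- how much there is at the end of the one of these that leads, in percent of the substrate charged: north-west

- in percentages every species weighs as the substrate in it: one ended chains A counts as two
- two of one species on the left: rate k times its square, two consumed each time
- run time (north-east): 30 s

    initiator → 2 initiating radical (k1 = 0.0148 s⁻¹)
    substrate + initiating radical → capped initiator + first chain carrier (k2 = 9.65 × 10⁶ M⁻¹ s⁻¹)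
    partner + first chain carrier ⇌ target + second chain carrier (K3 = 0.223, k3 = 80600 M⁻¹ s⁻¹)
    substrate + second chain carrier → by-product + first chain carrier (k4 = 1.78 × 10⁵ M⁻¹ s⁻¹)
    2 first chain carrier → ended chains A (k5 = 1.5 × 10⁸ M⁻¹ s⁻¹)
    2 second chain carrier → ended chains B (k6 = 3 × 10⁶ M⁻¹ s⁻¹)
    partner + target → over-reaction product (k7 = 0.151 M⁻¹ s⁻¹)
    partner → decomposition product (k8 = 2.10 × 10⁻⁵ s⁻¹)

**Start rate.** First chain carrier meets partner, giving target and second chain carrier. Second chain carrier meets substrate, giving by-product and first chain carrier, or meets target and steps back. Chains end mainly by coupling of first chain carriers, whose constant 1.5 × 10⁸ M⁻¹ s⁻¹ is far above the 3 × 10⁶ M⁻¹ s⁻¹ of second chain carriers. Setting ending equal to initiation, north-west starts by turning over 0.0237 s⁻¹ of its substrate charge. This rate goes with [partner] and the square root of [initiator].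

**The slowings.** Initiator decay, entering as a square root, averages a factor 0.897 over the run. Partner loss averages about 0.938, our estimate for a flask near equal substrate and target. The back-step is product inhibition: second chain carrier goes back on target 2.03 times as readily, at equal concentrations, as it goes forward on substrate, so at equal substrate and target the net rate falls to 0.330 of its value without the back-step.

**Turnover budget.** We call the start rate times both averaged factors and the time the turnover budget, the substrate charges the run would turn over without the back-step: 0.599 in north-west, 0.847 in south and 1.20 in north-east. Integrating the back-step, a given conversion costs ρ (the ratio above) times the logarithm of charge over remainder, less ρ minus one times the fraction converted. Equal substrate and target cost 0.892. North-east's budget exceeds that, so target leads there. South's falls narrowly short and north-west's clearly, so substrate leads in both. We expect substrate left at 41.2% north-east, 51.5% south and 60.8% north-west.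

**The result.** The forecast gives target at 55% north-east, then substrate at 50% south and substrate at 60% north-west, calling south “a close call”, and its north-east figure is for target, which our reckoning does not give apart from what went on to over-reaction product. The simulation has target leading north-east at 54.5% with substrate at 39.6%, substrate leading south at 50.7%, and substrate leading north-west at 60.6%.

**Less partner.** North-west's remaining substrate costs 0.611 on our curve, against its budget of 0.599. Its neighbour, charged with 1.60 equiv of partner, has a budget lower in proportion, 0.240, if we take the same partner factor. That is below the 0.892 for equal substrate and target. The neighbour ends at 30.0 s with substrate at 79.9%, a conversion costing 0.248, and target at 19.0%.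

The numbers belong to no real substance; the flask was simulated.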